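## Analysis of the target

Compound 24 is a germacranolide: a ten-membered carbocycle (C1–C10) fused at C6 and C7 to an α-methylene-γ-butyrolactone (O–C12(=O)–C11=C13). The ring holds a cross-conjugated dienone, C1=C2 (E), C3=O and C4=C5 (Z, methyl on C4); the Z alkene has the less stable angelate-type geometry and must be made kinetically and then kept. The ring stereocentres are C6 (S), C7 (R), C8 (R) and C10 (R). The lactone is cis-fused: H6, H7, H8 and the C10 hydroxyl lie on one face, while the lactone oxygen, C11, the C8 acyloxy group and the C10 methyl lie on the other, so the C8 and C10 oxygens are 1,3-anti. A fifth stereocentre sits in the (R)-2-methylbutanoyl group and comes in with the acid. Sensitive elements are: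
- the exocyclic methylene lactone, a Michael acceptor whose allylic C7–H becomes acidic whenever C8 is a carbonyl;
- the dienone and the tertiary allylic C10 alcohol (retro-aldol or elimination once C8 is a ketone);
- migration of the lactone from O6 to a free O8, and the epimerisable acyl α-carbon.

The difficulty is to close a ten-membered ring with two alkenes of opposite, defined geometry and to set the quaternary C10 carbinol, which is remote from C6 and C7. The strategy rests on the 1,3-relationship of the C8 oxygen and the C10 carbinol across C9: this is an aldol pattern, and it can be carried as a 2-isoxazoline made of C8, C9, C10, the C10 oxygen and a nitrogen on C8.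

## Retrosynthetic reasoning

**C8–O acyl bond.** Target 24 is cut to diol 22 and acid 23. The acylation comes last so that the acyl α-stereocentre meets no earlier reagent; the forward step must acylate the secondary C8 hydroxyl and leave the tertiary C10 hydroxyl free.

**C8–H bond.** Diol 22 is traced to β-hydroxy ketone 21. The C10 hydroxyl is then used to deliver hydride to C8 from its own face, which sets the 1,3-anti relationship without an external chiral reagent.

**N–O bond.** Ketone 21 is the unmasked form of isoxazoline 19 (via hydroxy imine 20). The forward step must cleave N–O reductively without touching the dienone or the methylene lactone.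

**C8–C9 and C10–O bonds (key disconnection).** Isoxazoline 19 is opened to nitrile oxide 18, which comes from oxime 16 through hydroximoyl chloride 17. The cut is made here because it is the only ring closure that also creates a stereocentre (C10) and delivers the C8/C10 oxygen pattern. Both alkene geometries are then fixed in an open chain, where they can be controlled, and the cycloaddition product is three steps from 24. The forward reaction has to close the ten-membered ring on the terminal C9=C10 alkene only, with the dipole carbon on C9 and on the correct face.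

**Oxidation level at C3 and C8.** Oxime 16 is traced through keto aldehyde 15 to diol 14 and its silyl ether 13. Both carbonyls are generated together and late, because the C8 aldehyde is the most fragile intermediate of the route.

**C3–C4 bond.** Carbinol 13 is cut to vinyl iodide 10 and dienal 12 (from methacrolein 11) by a chromium-mediated alkenyl–aldehyde coupling. This coupling attacks only an aldehyde and is neutral. An enone synthesis through strongly basic phosphorus carbanions is ruled out, since such reagents would add to the lactone carbonyl and to its exocyclic alkene.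

**C4=C5 bond.** Vinyl iodide 10 comes from aldehyde 9 by a Z-selective iodo-olefination; iodine cis to C6 becomes C3 cis to C6 after the coupling.

**C6–C7 bond and lactone.** Aldehyde 9 comes from lactone 7 by glycol cleavage via diol 8. Lactone 7 comes from hydroxy ester 6, which is cut to allylic bromide 4 and aldehyde 5. This Barbier allylation sets C6 and C7 in one step; the stereocentre of 5 is used as a relay and is then cut away. The (S)-aldehyde is required: anti (Felkin–Anh) addition gives the C6 configuration of 24, and the Z reagent gives the syn adduct, hence the cis lactone.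

**Allylic bromide.** Bromide 4 comes from adduct 3 by SN2' bromination, and 3 from methyl acrylate 1 and aldehyde 2.

## Alternatives that were turned down

**Alternative 1:** The C6–C7 bond is disconnected, reading the C6 hydroxyl and the C11=C13 methylene of carbinol A1 as the trace of a [2,3] shift. Backwards, the ten-membered ring becomes a thirteen-membered ether ring in which C6 is tied to C13 through oxygen. Forward, tin–lithium exchange at C6 gives an α-alkoxy carbanion whose Wittig–Still rearrangement contracts the ring to A1.
- For: the medium ring is never closed directly, one sigmatropic event makes C6–C7 with both stereocentres, and no Michael-acceptor lactone is present until the end. On these points it is stronger than the chosen route.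
- Against: the C6 carbanion is also allylic to C4=C5, so its configuration and the site of rearrangement are not secured. The C6/C7 relationship depends on a transannular transition state. C8 and C10 must be set separately beforehand, with three differentiated oxygen protecting groups and a C3 ketal.
- After A1 there remain PMB removal, two-stage oxidation of C12, lactonisation, three deprotections and the acylation.
- Comparison: the chosen route offers instead a key step that builds the C8/C10 pattern together with the ring, and a three-step end game from 19.

**Alternative 2:** The transannular C1–C5 bond is reconnected, so that dienone A2 is the ring-opened form of a 5,7-fused bicycle. Forward, ionisation of a C4 chloride gives an oxyallyl cation over C2–C4, whose conrotatory 4π opening (retro-Nazarov) cuts C1–C5 and forms both alkenes.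
- For: C6, C7, C8 and C10 could be set on a rigid bicycle, one step would reveal the whole dienone, and there is no entropic ring-closure problem. On control of the ring stereocentres it is stronger.
- Against: this electrocyclisation normally runs in the closing direction, and the strained E,Z-dienone of A2 can re-close. Which terminus becomes E and which Z is not controlled. The C10 hydroxyl next to the cationic terminus invites fragmentation or a 1,2-shift.
- A2 also lacks C13, so the methylene would have to be added by enolate chemistry in the presence of the dienone and a free tertiary alcohol.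
- Comparison: the chosen cycloaddition is a known reaction type at a demanding ring size. Its risk is kinetic, not a fight against thermodynamics.

**Alternative 3:** The C1–C10 bond is disconnected and a C3–C8 bond is added, so that ketone A3 is the ring-expanded product of a six-membered ring with two vicinal alkenyl groups, one on the C8 carbinol carbon. Forward, the C8 potassium alkoxide undergoes a chair [3,3] shift (anionic oxy-Cope) and the enolate is protonated to A3.
- For: this is the most dependable entry to ten-membered carbocycles, it is strongly driven, it transfers chirality to C10 and fixes the C4=C5 geometry, and it gives the same C8 ketone that the chosen route reduces. On certainty of ring formation it is clearly stronger.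
- Against: A3 is far from 24 in oxidation pattern. C1–C2 is saturated and must be dehydrogenated after the enol ether is hydrolysed. The C7 side chain is a methyl-bearing, PMB-protected alcohol that must be oxidised, lactonised and then desaturated to the exocyclic methylene. Two PMB ethers (on O10 and O12) must be told apart.
- Several of these steps are basic and act on a β-alkoxy ketone that can eliminate across C9–C10.
- Comparison: the chosen route accepts a less certain ring closure in exchange for a product, 19, that already has every carbon and the final oxidation pattern.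

Key step: step 10

## Route

Remark: glyceraldehyde acetonide is used as its (S)-enantiomer 5 (commercial, freshly distilled), because Felkin–Anh addition to the (R)-enantiomer would lead to the mirror-image lactone; germacrane numbering (C1–C13) is used for all intermediates.

Step 1
Reactants: 1 methyl acrylate; 2 (tert-butyldimethylsilyloxy)acetaldehyde
Product: 3 methyl 4-[(tert-butyldimethylsilyl)oxy]-3-hydroxy-2-methylidenebutanoate (racemic)
Conditions: DABCO (0.5 equiv), 1 (3 equiv, neat), rt
Reagents that add atoms: none
Why: Morita–Baylis–Hillman reaction: DABCO adds to 1, the zwitterionic enolate adds to the activated α-silyloxy aldehyde 2, and elimination returns the catalyst; the new carbinol centre is racemic and is erased in step 2.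

Step 2
Reactants: 3
Product: 4 methyl (2Z)-2-(bromomethyl)-4-[(tert-butyldimethylsilyl)oxy]but-2-enoate
Conditions: NBS, Me2S, CH2Cl2, 0 °C → rt
Reagents that add atoms: N-bromosuccinimide, O=C1CCC(=O)N1Br
Why: The alkoxysulfonium salt formed from 3 is displaced by bromide in the SN2' sense; the trisubstituted enoate should form as the more stable Z isomer (CH2OTBS trans to the ester), and the neutral conditions leave the silyl ether intact.

Step 3
Reactants: 4; 5 (S)-2,2-dimethyl-1,3-dioxolane-4-carbaldehyde
Product: 7 (4R,5R)-4-{[(tert-butyldimethylsilyl)oxy]methyl}-5-[(4S)-2,2-dimethyl-1,3-dioxolan-4-yl]-3-methylideneoxolan-2-one, via hydroxy ester 6 (not isolated)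
Conditions: Zn dust, THF/sat. aq NH4Cl, 0 °C → rt; then PPTS (cat.), toluene, 60 °C
Reagents that add atoms: none
Why: Barbier allylation: the allylzinc from 4 reacts at its γ-carbon through a chair transition state with the Z-placed CH2OTBS group axial, which gives the C6/C7 syn adduct, and Felkin–Anh approach anti to the dioxolane oxygen of 5 sets C6; acid-catalysed lactonisation of the γ-hydroxy ester then gives the cis lactone.

Step 4
Reactants: 7
Product: 9 (2R,3R)-3-{[(tert-butyldimethylsilyl)oxy]methyl}-4-methylidene-5-oxooxolane-2-carbaldehyde, via diol 8 (not isolated)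
Conditions: H5IO6, EtOAc, rt
Reagents that add atoms: none
Why: Periodic acid hydrolyses the terminal acetonide and cleaves the freed 1,2-diol in the same flask (glycol cleavage), which leaves C5 as the aldehyde; the lactone, the exocyclic alkene and the primary silyl ether should not be affected, and 9 is used at once.

Step 5
Reactants: 9
Product: 10 (4R,5R)-4-{[(tert-butyldimethylsilyl)oxy]methyl}-5-[(1Z)-2-iodoprop-1-en-1-yl]-3-methylideneoxolan-2-one
Conditions: [Ph3PEt]I, n-BuLi, THF, 0 °C; I2, −78 °C; NaN(SiMe3)2, −20 °C; then 9, −78 °C
Reagents that add atoms: ethyltriphenylphosphonium iodide, CC[P+](c1ccccc1)(c1ccccc1)c1ccccc1.[I-]; iodine, [I][I]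
Why: Stork–Zhao-type Wittig olefination with the α-iodo ylide should give the trisubstituted vinyl iodide with iodine cis to C6 (Z) under kinetic control; at −78 °C the ylide is expected to be consumed by the aldehyde faster than it can add to the methylene lactone.

Step 6
Reactants: 11 methacrolein
Product: 12 (2E)-4-methylpenta-2,4-dienal
Conditions: Ph3P=CHCHO, 11 (3 equiv), toluene, 70 °C (sealed)
Reagents that add atoms: (triphenylphosphoranylidene)acetaldehyde, O=CC=P(c1ccccc1)(c1ccccc1)c1ccccc1
Why: Wittig reaction of the stabilised formylmethylene ylide with the aldehyde of 11 gives the E enal; 11 is used in excess so that 12 is not homologated a second time.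

Step 7
Reactants: 10; 12
Product: 13 (4R,5S)-4-{[(tert-butyldimethylsilyl)oxy]methyl}-5-[(1Z,4E)-3-hydroxy-2,6-dimethylhepta-1,4,6-trien-1-yl]-3-methylideneoxolan-2-one (both C3 epimers)
Conditions: CrCl2 (4 equiv), NiCl2 (2 mol %), DMSO/THF, rt
Reagents that add atoms: none
Why: Nozaki–Hiyama–Kishi coupling: the alkenylchromium species forms from 10 with retention of the Z geometry and adds 1,2 to the aldehyde of 12 only, so the lactone, its exocyclic alkene and the silyl ether are untouched; the C3 carbinol forms as a mixture of epimers that converge in step 9.

Step 8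
Reactants: 13
Product: 14 (4R,5S)-5-[(1Z,4E)-3-hydroxy-2,6-dimethylhepta-1,4,6-trien-1-yl]-4-(hydroxymethyl)-3-methylideneoxolan-2-one (both C3 epimers)
Conditions: HF·pyridine, pyridine, THF, 0 °C → rt
Reagents that add atoms: none
Why: Desilylation with pyridine-buffered fluoride frees the C8 hydroxyl under weakly acidic conditions that should neither ionise the doubly allylic C3 alcohol nor trigger base-induced lactone migration to O8; removing the silyl group before C3 is oxidised avoids a hydroxy enone that could close by oxa-Michael addition to C5.

Step 9
Reactants: 14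
Product: 16 (4R,5S)-5-[(1Z,4E)-2,6-dimethyl-3-oxohepta-1,4,6-trien-1-yl]-4-[(E)-(hydroxyimino)methyl]-3-methylideneoxolan-2-one, via keto aldehyde 15 (not isolated)
Conditions: Dess–Martin periodinane (2.5 equiv), NaHCO3, CH2Cl2, 0 °C → rt; then NH2OH·HCl (1.05 equiv), NaOAc, EtOH/THF, 0 °C
Reagents that add atoms: hydroxylamine hydrochloride, Cl.NO
Why: Dess–Martin oxidation converts both alcohols (C3 to the cross-conjugated ketone, C8 to the aldehyde) without base, and the fragile aldehyde 15 is condensed at once with hydroxylamine at acetate-buffered pH, where the unhindered aldehyde should react far faster than the dienone carbonyl or the Michael acceptors.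

Step 10
Reactants: 16
Product: 19 (6S,7R,10R)-3-oxogermacra-1E,4Z,11(13)-trien-12,6-olide bridged from C8 to C10 by a 2-isoxazoline (C8=N–O–C10), via hydroximoyl chloride 17 (not isolated), via nitrile oxide 18 (not isolated)
Conditions: aq NaOCl, CH2Cl2, 0 °C → rt, slow addition of 16, final concentration about 1 mM
Reagents that add atoms: none
Why: Hypochlorite chlorinates the oxime to 17, loss of HCl gives nitrile oxide 18, and 18 adds to the C9=C10 alkene in a concerted, asynchronous [3+2] cycloaddition; the closest known reaction type is the intramolecular nitrile oxide–alkene cycloaddition used for macrocyclisation and followed by N–O cleavage to a β-hydroxy ketone. The ten-membered carbocycle closes in the endo (bridged) mode, with the dipole carbon C8 bonding to the terminal carbon C9 so that both alkene carbons become ring atoms, and the isoxazoline closes by the cycloaddition itself through the C10–O bond. The regiochemistry needed (carbon to CH2, oxygen to the substituted carbon) is the normal one for 1,1-disubstituted alkenes and is reinforced by the polarisation of the dienone terminus. Site selectivity is needed against three other alkenes: C4=C5 and C11=C13 cannot be reached without a bridgehead C=N bond in a small bicycle or a four-membered ring, but the C1=C2 enone alkene could close a seven-membered ring in the fused mode and is held back only by the much lower intrinsic reactivity of a 1,2-disubstituted dipolarophile compared with the terminal methylene. The new stereocentre C10 is controlled by the cis-fused lactone: the N–O end of the dipole should sweep across the ring face that carries H6 and H7, away from C11 and the lactone, which puts the ring oxygen on C10 on that face and gives (10R). The planar E,Z-dienone limits the conformations of the tether, and high dilution with slow addition suppresses dimerisation to the furoxan. The two-phase medium keeps the base in the aqueous layer, which protects the acidic C7–H.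

Step 11
Reactants: 19
Product: 21 (6S,7S,10R)-10-hydroxy-3,8-dioxogermacra-1E,4Z,11(13)-trien-12,6-olide, via hydroxy imine 20 (not isolated)
Conditions: Mo(CO)6, MeCN/H2O (10:1), 75 °C
Reagents that add atoms: water, O
Why: Mo(CO)6 cleaves the N–O bond reductively and the β-hydroxy imine 20 is hydrolysed by the water present, which unmasks the C8/C10 aldol; this reagent is known to spare alkenes, enones and lactones, and the neutral medium should limit retro-aldol cleavage and enolisation at C7.

Step 12
Reactants: 21
Product: 22 (6S,7R,8R,10R)-8,10-dihydroxy-3-oxogermacra-1E,4Z,11(13)-trien-12,6-olide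
Conditions: Me4NBH(OAc)3, MeCN/AcOH (1:1), −30 → −10 °C
Reagents that add atoms: none
Why: Evans–Saksena reduction: the C10 hydroxyl exchanges an acetate on boron and hydride is delivered intramolecularly to the C8 carbonyl on the face that carries the C10 oxygen, which is also the face opposite the lactone, so the 1,3-anti diol with (8R) should result; the dienone and the lactone have no directing hydroxyl in reach and should not be reduced.

Step 13
Reactants: 22; 23 (R)-2-methylbutanoic acid
Product: 24 (6S,7R,8R,10R)-10-hydroxy-8-[(2R)-2-methylbutanoyloxy]-3-oxogermacra-1E,4Z,11(13)-trien-12,6-olide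
Conditions: EDC·HCl, DMAP (cat.), CH2Cl2, 0 °C → rt
Reagents that add atoms: none
Why: Steglich esterification: the secondary C8 hydroxyl is acylated while the tertiary C10 hydroxyl stays free, and carbodiimide activation with catalytic DMAP at low temperature avoids the ketene pathway that would racemise the α-stereocentre of 23.

## Compound list

1 | methyl acrylate | C=CC(=O)OC | starting material
2 | (tert-butyldimethylsilyloxy)acetaldehyde | O=CCO[Si](C)(C)C(C)(C)C | starting material
3 | methyl 4-[(tert-butyldimethylsilyl)oxy]-3-hydroxy-2-methylidenebutanoate (racemic) | C=C(C(=O)OC)C(O)CO[Si](C)(C)C(C)(C)C | intermediate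
4 | methyl (2Z)-2-(bromomethyl)-4-[(tert-butyldimethylsilyl)oxy]but-2-enoate | COC(=O)/C(CBr)=C/CO[Si](C)(C)C(C)(C)C | intermediate
5 | (S)-2,2-dimethyl-1,3-dioxolane-4-carbaldehyde | O=C[C@@H]1COC(C)(C)O1 | starting material
6 | methyl (3R,4R)-3-{[(tert-butyldimethylsilyl)oxy]methyl}-4-[(4S)-2,2-dimethyl-1,3-dioxolan-4-yl]-4-hydroxy-2-methylidenebutanoate | C=C(C(=O)OC)[C@H](CO[Si](C)(C)C(C)(C)C)[C@@H](O)[C@@H]1COC(C)(C)O1 | intermediate
7 | (4R,5R)-4-{[(tert-butyldimethylsilyl)oxy]methyl}-5-[(4S)-2,2-dimethyl-1,3-dioxolan-4-yl]-3-methylideneoxolan-2-one (cis lactone) | C=C1C(=O)O[C@@H]([C@@H]2COC(C)(C)O2)[C@H]1CO[Si](C)(C)C(C)(C)C | intermediate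
8 | (4R,5R)-4-{[(tert-butyldimethylsilyl)oxy]methyl}-5-[(1S)-1,2-dihydroxyethyl]-3-methylideneoxolan-2-one | C=C1C(=O)O[C@@H]([C@@H](O)CO)[C@H]1CO[Si](C)(C)C(C)(C)C | intermediate
9 | (2R,3R)-3-{[(tert-butyldimethylsilyl)oxy]methyl}-4-methylidene-5-oxooxolane-2-carbaldehyde | C=C1C(=O)O[C@@H](C=O)[C@H]1CO[Si](C)(C)C(C)(C)C | intermediate
10 | (4R,5R)-4-{[(tert-butyldimethylsilyl)oxy]methyl}-5-[(1Z)-2-iodoprop-1-en-1-yl]-3-methylideneoxolan-2-one | C=C1C(=O)O[C@@H](/C=C(/C)I)[C@H]1CO[Si](C)(C)C(C)(C)C | intermediate
11 | methacrolein (2-methylprop-2-enal) | CC(=C)C=O | starting material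
12 | (2E)-4-methylpenta-2,4-dienal | O=C/C=C/C(C)=C | intermediate
13 | (4R,5S)-4-{[(tert-butyldimethylsilyl)oxy]methyl}-5-[(1Z,4E)-3-hydroxy-2,6-dimethylhepta-1,4,6-trien-1-yl]-3-methylideneoxolan-2-one (both C3 epimers) | C=C1C(=O)O[C@@H](/C=C(/C)C(O)/C=C/C(C)=C)[C@H]1CO[Si](C)(C)C(C)(C)C | intermediate
14 | (4R,5S)-5-[(1Z,4E)-3-hydroxy-2,6-dimethylhepta-1,4,6-trien-1-yl]-4-(hydroxymethyl)-3-methylideneoxolan-2-one (both C3 epimers) | C=C1C(=O)O[C@@H](/C=C(/C)C(O)/C=C/C(C)=C)[C@H]1CO | intermediate
15 | (2S,3S)-2-[(1Z,4E)-2,6-dimethyl-3-oxohepta-1,4,6-trien-1-yl]-4-methylidene-5-oxooxolane-3-carbaldehyde | C=C1C(=O)O[C@@H](/C=C(/C)C(=O)/C=C/C(C)=C)[C@H]1C=O | intermediate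
16 | (4R,5S)-5-[(1Z,4E)-2,6-dimethyl-3-oxohepta-1,4,6-trien-1-yl]-4-[(E)-(hydroxyimino)methyl]-3-methylideneoxolan-2-one | C=C1C(=O)O[C@@H](/C=C(/C)C(=O)/C=C/C(C)=C)[C@H]1/C=N/O | intermediate
17 | (2S,3S)-2-[(1Z,4E)-2,6-dimethyl-3-oxohepta-1,4,6-trien-1-yl]-N-hydroxy-4-methylidene-5-oxooxolane-3-carboximidoyl chloride | C=C1C(=O)O[C@@H](/C=C(/C)C(=O)/C=C/C(C)=C)[C@H]1C(Cl)=NO | intermediate
18 | (2S,3R)-2-[(1Z,4E)-2,6-dimethyl-3-oxohepta-1,4,6-trien-1-yl]-4-methylidene-5-oxooxolane-3-carbonitrile oxide | C=C1C(=O)O[C@@H](/C=C(/C)C(=O)/C=C/C(C)=C)[C@H]1C#[N+][O-] | intermediate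
19 | (6S,7R,10R)-3-oxogermacra-1E,4Z,11(13)-trien-12,6-olide bridged from C8 to C10 by a 2-isoxazoline (C8 is the C=N carbon, the ring oxygen is on C10) | C=C1C(=O)O[C@H]2/C=C(/C)C(=O)/C=C/[C@]3(C)ON=C(C3)[C@@H]12 | intermediate
20 | (6S,7R,10R)-10-hydroxy-8-imino-3-oxogermacra-1E,4Z,11(13)-trien-12,6-olide | C=C1C(=O)O[C@H]2/C=C(/C)C(=O)/C=C/[C@](C)(O)CC(=N)[C@@H]12 | intermediate
21 | (6S,7S,10R)-10-hydroxy-3,8-dioxogermacra-1E,4Z,11(13)-trien-12,6-olide | C=C1C(=O)O[C@H]2/C=C(/C)C(=O)/C=C/[C@](C)(O)CC(=O)[C@@H]12 | intermediate
22 | (6S,7R,8R,10R)-8,10-dihydroxy-3-oxogermacra-1E,4Z,11(13)-trien-12,6-olide | C=C1C(=O)O[C@H]2/C=C(/C)C(=O)/C=C/[C@](C)(O)C[C@@H](O)[C@@H]12 | intermediate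
23 | (R)-2-methylbutanoic acid | CC[C@@H](C)C(=O)O | starting material
24 | (6S,7R,8R,10R)-10-hydroxy-8-[(2R)-2-methylbutanoyloxy]-3-oxogermacra-1E,4Z,11(13)-trien-12,6-olide (CNP0315499.3) | C=C1C(=O)O[C@H]2/C=C(/C)C(=O)/C=C/[C@](C)(O)C[C@@H](OC(=O)[C@H](C)CC)[C@@H]12 | target

## Step count and least certain steps

Total step count: 13. Longest linear sequence: 12 steps (steps 1–5 and 7–13); step 6 is a one-step side branch.

**Step 10 (key step).** The most likely failure is that nitrile oxide 18 is consumed by easier pathways than the ten-membered closure. These are dimerisation to the furoxan and, above all, fused-mode addition to the C1=C2 enone alkene, which closes a seven-membered ring and is entropically favoured even though that alkene is intrinsically less reactive. In addition, attack on the other face of C9=C10 would give the C10 epimer, and hypochlorite or base at the interface may erode C7 or attack the dienone.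

Fallback: the isoxazoline is made intermolecularly and the ring is closed at C3–C4, setting out from vinyl iodide 10.
- Buffered HF·pyridine gives alcohol F1.
- Dess–Martin oxidation gives aldehyde F2, and hydroxylamine gives oxime F3.
- Oxidation of F3 with PhI(OAc)2 in MeOH in the presence of an excess of dienal 12 generates nitrile oxide F4. F4 should add to the terminal alkene of 12 to give isoxazoline enal F5. C10 is not controlled here, so the (10R) epimer would have to be separated.
- Intramolecular Nozaki–Hiyama–Kishi coupling of F5 (CrCl2, catalytic NiCl2, DMSO/THF, high dilution) closes the ten-membered ring to carbinol F6.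
- Dess–Martin oxidation of F6 returns to the route at 19.

**Step 9.** Keto aldehyde 15 can enolise toward C7, which is α to the aldehyde and γ to the lactone carbonyl. This would epimerise C7 or move the exocyclic alkene into the ring. Hydroxylamine may also add in conjugate fashion.

Fallback: the nitrile oxide is made from a primary nitro compound so that C8 is never an aldehyde, setting out from 13.
- Dess–Martin oxidation gives trienone silyl ether F7, and buffered HF·pyridine gives hydroxy trienone F8. F8 must be kept from base because of possible oxa-Michael closure onto C5.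
- PPh3, I2 and imidazole give iodide F9, and AgNO2 in Et2O gives nitro compound F10.
- Dehydration of F10 with PhNCO and catalytic Et3N at high dilution gives nitrile oxide 18, which closes to 19 as in step 10.

**Step 3.** Facial selectivity toward 5 or syn selectivity may be poor if the allylzinc equilibrates its geometry. 1,4-Elimination of the silyloxy group from the organozinc is also possible.

Fallback: a configurationally defined allylboronate is used, setting out from 4.
- B2pin2 with catalytic Pd2(dba)3 in toluene converts 4 into allylboronate F11.
- Thermal allylboration of 5 through a closed chair transition state gives borate F12.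
- Acidic work-up of F12 gives 6 and then lactone 7, where the route is rejoined.

**Step 5.** The basic, nucleophilic ylide or residual amide base may add to the methylene lactone or epimerise C6 of the α-acyloxy aldehyde. Z selectivity may be incomplete.

Fallback: the halide is introduced by a trans-selective cross-coupling, setting out from 9.
- Preformed CBr4/PPh3 reagent in CH2Cl2 at 0 °C gives dibromoalkene F13.
- Monomethylation with Me2Zn and Pd(PtBu3)2 replaces the bromine trans to C6 and gives (Z)-vinyl bromide F14.
- F14 is coupled with 12 under the conditions of step 7 (more NiCl2, DMF) to rejoin the route at 13.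

**Step 12.** Ligand exchange at the hindered tertiary C10 hydroxyl may be slow, or the ring conformation may expose the other carbonyl face, so that facial control is lost. The freed C8 hydroxyl may also attack the lactone carbonyl.

Fallback: if reduction of 21 gives mainly the 8-epimeric diol F15 (it can also be made deliberately from 21 with Et2BOMe and NaBH4 at −78 °C), Mitsunobu esterification of F15 with acid 23 (PPh3, DIAD, THF, 0 °C) inverts C8 and gives 24 directly.

## Further compounds

F1 | step 10 | (4R,5R)-4-(hydroxymethyl)-5-[(1Z)-2-iodoprop-1-en-1-yl]-3-methylideneoxolan-2-one | C=C1C(=O)O[C@@H](/C=C(/C)I)[C@H]1CO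
F2 | step 10 | (2R,3S)-2-[(1Z)-2-iodoprop-1-en-1-yl]-4-methylidene-5-oxooxolane-3-carbaldehyde | C=C1C(=O)O[C@@H](/C=C(/C)I)[C@H]1C=O
F3 | step 10 | oxime of F2, (E)-(hydroxyimino)methyl group on C7 | C=C1C(=O)O[C@@H](/C=C(/C)I)[C@H]1/C=N/O
F4 | step 10 | nitrile oxide derived from F3 | C=C1C(=O)O[C@@H](/C=C(/C)I)[C@H]1C#[N+][O-]
F5 | step 10 | 3-substituted (5R)-5-methyl-5-[(1E)-3-oxoprop-1-en-1-yl]-2-isoxazoline carrying the vinyl iodide lactone at C3 of the isoxazoline (germacrane C10 R) | C=C1C(=O)O[C@@H](/C=C(/C)I)[C@H]1C2=NO[C@@](C)(/C=C/C=O)C2
F6 | step 10 | C3 carbinol of 19 (both C3 epimers) | C=C1C(=O)O[C@H]2/C=C(/C)C(O)/C=C/[C@]3(C)ON=C(C3)[C@@H]12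
F7 | step 9 | (4R,5S)-4-{[(tert-butyldimethylsilyl)oxy]methyl}-5-[(1Z,4E)-2,6-dimethyl-3-oxohepta-1,4,6-trien-1-yl]-3-methylideneoxolan-2-one | C=C1C(=O)O[C@@H](/C=C(/C)C(=O)/C=C/C(C)=C)[C@H]1CO[Si](C)(C)C(C)(C)C
F8 | step 9 | (4R,5S)-5-[(1Z,4E)-2,6-dimethyl-3-oxohepta-1,4,6-trien-1-yl]-4-(hydroxymethyl)-3-methylideneoxolan-2-one | C=C1C(=O)O[C@@H](/C=C(/C)C(=O)/C=C/C(C)=C)[C@H]1CO
F9 | step 9 | C8 iodide corresponding to F8 (iodomethyl on C7) | C=C1C(=O)O[C@@H](/C=C(/C)C(=O)/C=C/C(C)=C)[C@H]1CI
F10 | step 9 | C8 nitro compound corresponding to F8 (nitromethyl on C7) | C=C1C(=O)O[C@@H](/C=C(/C)C(=O)/C=C/C(C)=C)[C@H]1C[N+](=O)[O-]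
F11 | step 3 | methyl (2E)-4-[(tert-butyldimethylsilyl)oxy]-2-[(4,4,5,5-tetramethyl-1,3,2-dioxaborolan-2-yl)methyl]but-2-enoate (CH2OTBS cis to CH2B) | COC(=O)/C(CB1OC(C)(C)C(C)(C)O1)=C/CO[Si](C)(C)C(C)(C)C
F12 | step 3 | O-pinacolboryl derivative of hydroxy ester 6 | C=C(C(=O)OC)[C@H](CO[Si](C)(C)C(C)(C)C)[C@@H](OB1OC(C)(C)C(C)(C)O1)[C@@H]1COC(C)(C)O1
F13 | step 5 | (4R,5R)-4-{[(tert-butyldimethylsilyl)oxy]methyl}-5-(2,2-dibromoethenyl)-3-methylideneoxolan-2-one | C=C1C(=O)O[C@@H](C=C(Br)Br)[C@H]1CO[Si](C)(C)C(C)(C)C
F14 | step 5 | (4R,5R)-5-[(1Z)-2-bromoprop-1-en-1-yl]-4-{[(tert-butyldimethylsilyl)oxy]methyl}-3-methylideneoxolan-2-one | C=C1C(=O)O[C@@H](/C=C(/C)Br)[C@H]1CO[Si](C)(C)C(C)(C)C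
F15 | step 12 | (6S,7R,8S,10R)-8,10-dihydroxy-3-oxogermacra-1E,4Z,11(13)-trien-12,6-olide (8-epimer of 22) | C=C1C(=O)O[C@H]2/C=C(/C)C(=O)/C=C/[C@](C)(O)C[C@H](O)[C@@H]12
A1 | alternative 1 | ten-membered C6 carbinol with C3 dioxolane ketal, C10 triethylsilyl ether, C8 tert-butyldimethylsilyl ether and a 3-(4-methoxybenzyloxy)prop-1-en-2-yl group on C7 | O[C@H]1/C=C(/C)C2(OCCO2)/C=C/[C@](C)(O[Si](CC)(CC)CC)C[C@@H](O[Si](C)(C)C(C)(C)C)[C@H]1C(=C)COCc1ccc(OC)cc1
A2 | alternative 2 | ten-membered 1E,4Z-dienone 12,6-lactone without C13, C10 hydroxyl free, C8 tert-butyldimethylsilyl ether | C1C(=O)O[C@H]2/C=C(/C)C(=O)/C=C/[C@](C)(O)C[C@@H](O[Si](C)(C)C(C)(C)C)[C@@H]12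
A3 | alternative 3 | ten-membered C8 ketone with C3 methyl enol ether, C10 4-methoxybenzyl ether, C6 tert-butyldimethylsilyl ether and a 1-(4-methoxybenzyloxy)propan-2-yl group on C7 | O=C1C[C@@](C)(OCc2ccc(OC)cc2)C/C=C(OC)/C(C)=C\[C@H](O[Si](C)(C)C(C)(C)C)[C@@H]1[C@H](C)COCc1ccc(OC)cc1
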